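**Strategy.** Everything rests on cutting the CH2–CH2 bond (C-3–C-4, chromane numbering) of the dihydropyran ring fused to ring B. Its O-1–C-2(CH3)2–C-3 unit is a tert-butyl aryl ether in which one methyl group has become C-3. Since C-2 is quaternary, a carbene at C-4 can only reach primary C–H bonds, through a six-membered transition state. The key step therefore turns the N-sulfonylhydrazone of 5-bromo-2-tert-butoxybenzaldehyde into 6-bromo-2,2-dimethylchromane by silver-carbene 1,6-C–H insertion. The bromide is carried on to a 7-hydroxyisoflavone; transfer hydrogenation with dynamic kinetic resolution, reoxidation and a closing aromatic Claisen rearrangement set the (3R) centre and deliver the 8-prenyl 7-phenol.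

Key step: step 3

Remark: "chromane C-n" means the 2,2-dimethylchromane unit and "isoflavanone C-n" the chromanone core; reagents 4 and 8 are assumed to be purchasable (4 is otherwise one step from the sulfonyl chloride and hydrazine).

**Step 1**
Reactants: 1 5-bromo-2-fluorobenzaldehyde; 2 potassium tert-butoxide
Product: 3 5-bromo-2-(tert-butoxy)benzaldehyde
Conditions: KOtBu, THF, 0 °C to rt
Reagents that add atoms: potassium tert-butoxide CC(C)(C)[O-].[K+]
Why: Nucleophilic aromatic substitution (SNAr): the fluoride ortho to the formyl group is activated for addition–elimination, and the aldehyde has no α-hydrogen, so reversible alkoxide addition to C=O should do no harm.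

**Step 2**
Reactants: 3 5-bromo-2-(tert-butoxy)benzaldehyde; 4 2-(trifluoromethyl)benzenesulfonohydrazide
Product: 5 (E)-N'-[5-bromo-2-(tert-butoxy)benzylidene]-2-(trifluoromethyl)benzenesulfonohydrazide
Conditions: MeOH, rt, product collected by filtration
Reagents that add atoms: 2-(trifluoromethyl)benzenesulfonohydrazide NNS(=O)(=O)c1ccccc1C(F)(F)F
Why: Hydrazone condensation of an aryl aldehyde with a sulfonyl hydrazide is fast and selective, and the product should crystallise free of water and methanol, which the next step does not tolerate.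

**Step 3**
Reactants: 5 (E)-N'-[5-bromo-2-(tert-butoxy)benzylidene]-2-(trifluoromethyl)benzenesulfonohydrazide
Product: 7 6-bromo-2,2-dimethylchromane, via 4-bromo-1-(tert-butoxy)-2-(diazomethyl)benzene 6 (not isolated)
Conditions: NaH, TpBr3Ag(thf) (10 mol %), PhCF3 (0.02 M), 40 to 60 °C
Reagents that add atoms: none
Why: Proposed new method: NaH deprotonates 5 and the salt should lose sulfinate (Bamford–Stevens) to give diazoalkane 6, which silver turns into an electrophilic aryl carbene at the future chromane C-4; because C-2 is quaternary, the only C(sp3)–H bonds in reach are the nine equivalent primary ones of the tert-butoxy group, so a concerted three-centre insertion through a six-membered transition state forms C-3–C-4 and closes the dihydropyran ring (six-membered ring, carbene 1,6-C–H insertion). The closest known reaction types are the silver-catalysed intermolecular insertion of aryl carbenes from N-triftosylhydrazones into unactivated alkane C–H bonds and the intramolecular insertion of free aryl carbenes into ortho tert-butyl and alkoxy groups. No stereocentre is formed. The step needs insertion to outrun carbene dimerisation and azine formation; slow release of 6 from the salt, high dilution, a solvent without C(sp3)–H bonds and the ortho tert-butoxy group holding its methyl groups over the carbene carbon should secure this. The aryl bromide is inert to silver carbenes.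

**Step 4**
Reactants: 7 6-bromo-2,2-dimethylchromane; 8 (2-tert-butoxy-2-oxoethyl)zinc bromide
Product: 9 tert-butyl 2-(2,2-dimethylchroman-6-yl)acetate
Conditions: Pd(dba)2 (2 mol %), Q-Phos (2 mol %), THF, rt
Reagents that add atoms: (2-tert-butoxy-2-oxoethyl)zinc bromide CC(C)(C)OC(=O)C[Zn]Br
Why: Pd-catalysed Negishi-type α-arylation of a Reformatsky zinc enolate with an aryl bromide; the neutral zinc enolate should avoid diarylation and ester condensation.

**Step 5**
Reactants: 9 tert-butyl 2-(2,2-dimethylchroman-6-yl)acetate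
Product: 10 2-(2,2-dimethylchroman-6-yl)acetic acid
Conditions: TFA, CH2Cl2, 0 °C to rt
Reagents that add atoms: none
Why: Acidolysis of the tert-butyl ester (E1 loss of isobutene); the cyclic tertiary aryl ether of the chromane re-closes if it ionises and should survive.

**Step 6**
Reactants: 10 2-(2,2-dimethylchroman-6-yl)acetic acid; 11 resorcinol; 12 N,N-dimethylformamide
Product: 14 3-(2,2-dimethylchroman-6-yl)-7-hydroxy-4H-chromen-4-one, via 1-(2,4-dihydroxyphenyl)-2-(2,2-dimethylchroman-6-yl)ethan-1-one 13 (not isolated)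
Conditions: BF3·OEt2, 85 °C; then DMF, MsCl, 60 °C
Reagents that add atoms: resorcinol Oc1cccc(O)c1; N,N-dimethylformamide CN(C)C=O
Why: Friedel–Crafts (Hoesch-type) C-acylation of resorcinol at C-4 gives deoxybenzoin 13, whose activated methylene is formylated by the DMF/MsCl Vilsmeier-type reagent and cyclises onto the ortho hydroxyl (one-pot deoxybenzoin route to isoflavones).

**Step 7**
Reactants: 15 2-methylbut-3-en-2-ol; 16 di-tert-butyl dicarbonate
Product: 17 tert-butyl 2-methylbut-3-en-2-yl carbonate
Conditions: n-BuLi, THF, −78 °C; then Boc2O, to rt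
Reagents that add atoms: di-tert-butyl dicarbonate CC(C)(C)OC(=O)OC(=O)OC(C)(C)C
Why: O-acylation of the lithium tertiary alkoxide with Boc2O gives the mixed carbonate used as π-allyl precursor.

**Step 8**
Reactants: 14 3-(2,2-dimethylchroman-6-yl)-7-hydroxy-4H-chromen-4-one; 17 tert-butyl 2-methylbut-3-en-2-yl carbonate
Product: 18 3-(2,2-dimethylchroman-6-yl)-7-(2-methylbut-3-en-2-yloxy)-4H-chromen-4-one
Conditions: Pd(PPh3)4 (5 mol %), THF, 0 °C
Reagents that add atoms: tert-butyl 2-methylbut-3-en-2-yl carbonate C=CC(C)(C)OC(=O)OC(C)(C)C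
Why: Pd-catalysed decarboxylative O-allylation (Tsuji–Trost): under kinetic control at low temperature the phenoxide should attack the more substituted terminus of the 1,1-dimethylallyl–Pd ion pair and give the tertiary (reverse-prenyl) aryl ether.

**Step 9**
Reactants: 18 3-(2,2-dimethylchroman-6-yl)-7-(2-methylbut-3-en-2-yloxy)-4H-chromen-4-one
Product: 20 (3R,4R)-3-(2,2-dimethylchroman-6-yl)-7-(2-methylbut-3-en-2-yloxy)chroman-4-ol (cis), via racemic 3-(2,2-dimethylchroman-6-yl)-7-(2-methylbut-3-en-2-yloxy)chroman-4-one 19 (not isolated)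
Conditions: RuCl[(R,R)-TsDPEN](p-cymene) (5 mol %), HCO2H/Et3N, EtOAc, 40 °C
Reagents that add atoms: none
Why: Noyori–Ikariya asymmetric transfer hydrogenation with dynamic kinetic resolution: conjugate reduction gives 19, which racemises through its enol under Et3N while the (R,R)-catalyst should reduce the (3R)-ketone faster, setting C-4 as R by catalyst control and C-3 as R through the cis relation; the terminal alkene has no allylic hydrogen and should stay untouched.

**Step 10**
Reactants: 20 (3R,4R)-3-(2,2-dimethylchroman-6-yl)-7-(2-methylbut-3-en-2-yloxy)chroman-4-ol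
Product: 21 (3R)-3-(2,2-dimethylchroman-6-yl)-7-(2-methylbut-3-en-2-yloxy)chroman-4-one
Conditions: Dess–Martin periodinane, CH2Cl2, 0 °C to rt
Reagents that add atoms: none
Why: Dess–Martin oxidation of the benzylic alcohol under near-neutral conditions removes the auxiliary C-4 centre and should leave the enolisable C-3 centre intact.

**Step 11**
Reactants: 21 (3R)-3-(2,2-dimethylchroman-6-yl)-7-(2-methylbut-3-en-2-yloxy)chroman-4-one
Product: 22 (3R)-3-(2,2-dimethylchroman-6-yl)-7-hydroxy-8-(3-methylbut-2-en-1-yl)chroman-4-one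
Conditions: degassed PhMe, 120 °C, sealed tube, Ar
Reagents that add atoms: none
Why: Aromatic Claisen rearrangement ([3,3]-sigmatropic shift, then tautomerisation) of the 1,1-dimethylallyl aryl ether should go to C-8, the ortho position flanked by O-1 and O-7, giving the prenyl group and the free phenol with no added acid or base that could racemise C-3.

**Compound list**
1 | 5-bromo-2-fluorobenzaldehyde | O=Cc1cc(Br)ccc1F | starting material
2 | potassium tert-butoxide | CC(C)(C)[O-].[K+] | starting material
3 | 5-bromo-2-(tert-butoxy)benzaldehyde | CC(C)(C)Oc1ccc(Br)cc1C=O | intermediate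
4 | 2-(trifluoromethyl)benzenesulfonohydrazide | NNS(=O)(=O)c1ccccc1C(F)(F)F | starting material
5 | (E)-N'-[5-bromo-2-(tert-butoxy)benzylidene]-2-(trifluoromethyl)benzenesulfonohydrazide | CC(C)(C)Oc1ccc(Br)cc1/C=N/NS(=O)(=O)c1ccccc1C(F)(F)F | intermediate
6 | 4-bromo-1-(tert-butoxy)-2-(diazomethyl)benzene | CC(C)(C)Oc1ccc(Br)cc1C=[N+]=[N-] | intermediate (not isolated)
7 | 6-bromo-2,2-dimethylchromane | CC1(C)CCc2cc(Br)ccc2O1 | intermediate
8 | (2-tert-butoxy-2-oxoethyl)zinc bromide | CC(C)(C)OC(=O)C[Zn]Br | starting material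
9 | tert-butyl 2-(2,2-dimethylchroman-6-yl)acetate | CC(C)(C)OC(=O)Cc1ccc2c(c1)CCC(C)(C)O2 | intermediate
10 | 2-(2,2-dimethylchroman-6-yl)acetic acid | OC(=O)Cc1ccc2c(c1)CCC(C)(C)O2 | intermediate
11 | resorcinol | Oc1cccc(O)c1 | starting material
12 | N,N-dimethylformamide | CN(C)C=O | starting material
13 | 1-(2,4-dihydroxyphenyl)-2-(2,2-dimethylchroman-6-yl)ethan-1-one | O=C(Cc1ccc2c(c1)CCC(C)(C)O2)c1ccc(O)cc1O | intermediate (not isolated)
14 | 3-(2,2-dimethylchroman-6-yl)-7-hydroxy-4H-chromen-4-one | O=c1c(-c2ccc3c(c2)CCC(C)(C)O3)coc2cc(O)ccc12 | intermediate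
15 | 2-methylbut-3-en-2-ol | CC(C)(O)C=C | starting material
16 | di-tert-butyl dicarbonate | CC(C)(C)OC(=O)OC(=O)OC(C)(C)C | starting material
17 | tert-butyl 2-methylbut-3-en-2-yl carbonate | C=CC(C)(C)OC(=O)OC(C)(C)C | intermediate
18 | 3-(2,2-dimethylchroman-6-yl)-7-(2-methylbut-3-en-2-yloxy)-4H-chromen-4-one | C=CC(C)(C)Oc1ccc2c(c1)occ(-c1ccc3c(c1)CCC(C)(C)O3)c2=O | intermediate
19 | racemic 3-(2,2-dimethylchroman-6-yl)-7-(2-methylbut-3-en-2-yloxy)chroman-4-one | C=CC(C)(C)Oc1ccc2c(c1)OCC(c1ccc3c(c1)CCC(C)(C)O3)C2=O | intermediate (not isolated)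
20 | (3R,4R)-3-(2,2-dimethylchroman-6-yl)-7-(2-methylbut-3-en-2-yloxy)chroman-4-ol | C=CC(C)(C)Oc1ccc2c(c1)OC[C@@H](c1ccc3c(c1)CCC(C)(C)O3)[C@H]2O | intermediate
21 | (3R)-3-(2,2-dimethylchroman-6-yl)-7-(2-methylbut-3-en-2-yloxy)chroman-4-one | C=CC(C)(C)Oc1ccc2c(c1)OC[C@@H](c1ccc3c(c1)CCC(C)(C)O3)C2=O | intermediate
22 | (3R)-3-(2,2-dimethylchroman-6-yl)-7-hydroxy-8-(3-methylbut-2-en-1-yl)chroman-4-one | CC(C)=CCc1c(O)ccc2c1OC[C@@H](c1ccc3c(c1)CCC(C)(C)O3)C2=O | target

**Step count.** Total: 11 steps. Longest linear sequence: 10 steps (steps 1–6 and 8–11; step 7 is a side branch).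

**Steps most likely to fail**

1. Step 3 (proposed new method). The carbene may dimerise or be trapped by diazoalkane as azine faster than it inserts into the strong primary C–H bond. The fallback sets out from 1 and comes back at 7, using known chemistry that closes the same ring as an alkene. SNAr of 1 with the sodium alkoxide of 15 (NaH, THF) should give 5-bromo-2-(2-methylbut-3-en-2-yloxy)benzaldehyde F1. Wittig methylenation (Ph3PCH3Br, KOtBu, THF) should give 4-bromo-2-ethenyl-1-(2-methylbut-3-en-2-yloxy)benzene F2. Ring-closing metathesis (Grubbs II, CH2Cl2, 40 °C) should give 6-bromo-2,2-dimethyl-2H-chromene F3. Diimide reduction (2-nitrobenzenesulfonohydrazide, Et3N, CH2Cl2, rt) should saturate the C-3–C-4 alkene without touching the aryl bromide and give 7.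

2. Step 11. The C-3 centre may racemise by thermal enolisation once the acidic phenol is present, and part of the material may rearrange to C-6. The fallback sets out from 18 and comes back at 22, moving the Claisen step before the stereocentre exists. Heating 18 in N,N-diethylaniline should give 3-(2,2-dimethylchroman-6-yl)-7-hydroxy-8-(3-methylbut-2-en-1-yl)-4H-chromen-4-one F4, from which any C-6 isomer is separated. Silylation (TIPSCl, imidazole, DMF) should give the 7-triisopropylsilyl ether F5. Transfer hydrogenation as in step 9 should give the (3R,4R)-chroman-4-ol F6. Dess–Martin oxidation should give the (3R)-chroman-4-one F7. Buffered desilylation (TBAF, AcOH, THF, 0 °C) should give 22.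

3. Step 8. Pd(0) may re-ionise the tertiary allyl aryl ether of this acidic phenol, which would lead to the linear prenyl ether or to C-allylation. The fallback sets out from 14 and comes back at 18 without a π-allyl intermediate. Copper-catalysed propargylation (3-chloro-3-methylbut-1-yne, CuCl2 cat., DBU, MeCN, 0 °C) should give 3-(2,2-dimethylchroman-6-yl)-7-(2-methylbut-3-yn-2-yloxy)-4H-chromen-4-one F8. Lindlar semihydrogenation (H2, Pd/CaCO3–Pb, quinoline, EtOAc) should give 18.

**Further compounds**
F1 | step 3 | 5-bromo-2-(2-methylbut-3-en-2-yloxy)benzaldehyde | C=CC(C)(C)Oc1ccc(Br)cc1C=O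
F2 | step 3 | 4-bromo-2-ethenyl-1-(2-methylbut-3-en-2-yloxy)benzene | C=CC(C)(C)Oc1ccc(Br)cc1C=C
F3 | step 3 | 6-bromo-2,2-dimethyl-2H-chromene | CC1(C)C=Cc2cc(Br)ccc2O1
F4 | step 11 | 3-(2,2-dimethylchroman-6-yl)-7-hydroxy-8-(3-methylbut-2-en-1-yl)-4H-chromen-4-one | CC(C)=CCc1c(O)ccc2c1occ(-c1ccc3c(c1)CCC(C)(C)O3)c2=O
F5 | step 11 | 3-(2,2-dimethylchroman-6-yl)-8-(3-methylbut-2-en-1-yl)-7-(triisopropylsilyloxy)-4H-chromen-4-one | CC(C)=CCc1c(O[Si](C(C)C)(C(C)C)C(C)C)ccc2c1occ(-c1ccc3c(c1)CCC(C)(C)O3)c2=O
F6 | step 11 | (3R,4R)-3-(2,2-dimethylchroman-6-yl)-8-(3-methylbut-2-en-1-yl)-7-(triisopropylsilyloxy)chroman-4-ol | CC(C)=CCc1c(O[Si](C(C)C)(C(C)C)C(C)C)ccc2c1OC[C@@H](c1ccc3c(c1)CCC(C)(C)O3)[C@H]2O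
F7 | step 11 | (3R)-3-(2,2-dimethylchroman-6-yl)-8-(3-methylbut-2-en-1-yl)-7-(triisopropylsilyloxy)chroman-4-one | CC(C)=CCc1c(O[Si](C(C)C)(C(C)C)C(C)C)ccc2c1OC[C@@H](c1ccc3c(c1)CCC(C)(C)O3)C2=O
F8 | step 8 | 3-(2,2-dimethylchroman-6-yl)-7-(2-methylbut-3-yn-2-yloxy)-4H-chromen-4-one | C#CC(C)(C)Oc1ccc2c(c1)occ(-c1ccc3c(c1)CCC(C)(C)O3)c2=O
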